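**Retrosynthetic overview**
- Last step is global O-debenzylation; the C1 ketone comes from oxidation of a C1 carbinol that serves as a temporary stereochemical relay.
- The tetralone carbocycle is the last ring formed, by intramolecular aldol of the aryl benzyl ketone (C4) onto a methyl ketone (C3), with C3 steered by the C1 silyloxy centre.
- Key union C4–C9: intermolecular boron aldol of a ring A arylacetic thioester with the ring B benzaldehyde, then oxidation and decarboxylative removal of the thioester.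
- Both arenes come from methyl 3,5-dihydroxyphenylacetate. Ring A: formylation, then Brown allylation (sets C1). Ring B: dioxinone Claisen acylation and thermolysis to the 4-hydroxy-2-pyrone, O-benzylation, formylation.
- Ring order: pyrone first (fragment B), a transient δ-lactone on ring A, carbocycle last.

Assumption: the target is read as (3R,4S), with 3-OH and 4-aroyl cis; labels C1–C4 and C9 (ketone carbon between C4 and ring B) follow the target's tetralone numbering throughout, ring A being the tetralone arene and ring B the benzoyl arene.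

**Route**

Step 1
Reactants: 1 methyl 2-(3,5-dihydroxyphenyl)acetate
Product: 2 methyl 2-[3,5-bis(benzyloxy)phenyl]acetate
Conditions: BnBr, K2CO3, DMF, 60 °C
Reagents that add atoms: benzyl bromide, BrCc1ccccc1
Why: Williamson etherification in which K2CO3 deprotonates only the phenols (pKa about 10), giving benzyl ethers that survive every later step and fall together in the final hydrogenolysis; no stereocentre.

Step 2
Reactants: 2 methyl 2-[3,5-bis(benzyloxy)phenyl]acetate
Product: 3 methyl 2-[3,5-bis(benzyloxy)-2-formylphenyl]acetate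
Conditions: POCl3, DMF, 0 to 50 °C; then aq. NaOAc
Reagents that add atoms: N,N-dimethylformamide, CN(C)C=O; water, O
Why: Vilsmeier–Haack formylation of the electron-rich 1,3-dialkoxyarene goes ortho to the CH2CO2Me arm (para to one OBn, ortho to the other, the site between the two OBn groups being more hindered), which installs the future C1; no stereocentre.

Step 3
Reactants: 3 methyl 2-[3,5-bis(benzyloxy)-2-formylphenyl]acetate
Product: 5 (1S)-6,8-bis(benzyloxy)-1-(prop-2-en-1-yl)isochroman-3-one, via hydroxy ester 4 (not isolated)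
Conditions: (−)-Ipc2B(allyl), Et2O, −78 °C to rt; HOCH2CH2NH2; then DBU (cat.), CH2Cl2, rt
Reagents that add atoms: (−)-Ipc2B(allyl), C=CCB(C1CC2CC(C1C)C2(C)C)C1CC2CC(C1C)C2(C)C
Why: Brown allylboration through a chair six-membered transition state delivers allyl to the Si face of the aryl aldehyde (the (+)-α-pinene-derived reagent gives the S carbinol, as with benzaldehyde, about 95% ee), and DBU-catalysed transesterification then closes the δ-lactone, whose recrystallisation raises the ee.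

Step 4
Reactants: 5 (1S)-6,8-bis(benzyloxy)-1-(prop-2-en-1-yl)isochroman-3-one
Product: 8 2-[3,5-bis(benzyloxy)-2-[(1S)-1-[(tert-butyldimethylsilyl)oxy]but-3-en-1-yl]phenyl]acetic acid, via lithium hydroxy carboxylate 6 (not isolated), via bis-silyl derivative 7 (not isolated)
Conditions: LiOH, THF/H2O, rt; evaporate; TBSOTf, 2,6-lutidine, CH2Cl2, 0 °C; then K2CO3, MeOH/THF/H2O, rt; citric acid work-up
Reagents that add atoms: LiOH, [Li+].[OH-]; tert-butyldimethylsilyl triflate, CC(C)(C)[Si](C)(C)OS(=O)(=O)C(F)(F)F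
Why: Saponification opens the lactone, double silylation blocks relactonisation and carbonate methanolysis cleaves only the labile silyl ester (standard seco-acid protection), so C1 stays S and never meets acid strong enough to ionise this electron-rich benzylic position.

Step 5
Reactants: 8 2-[3,5-bis(benzyloxy)-2-[(1S)-1-[(tert-butyldimethylsilyl)oxy]but-3-en-1-yl]phenyl]acetic acid
Product: 9 S-ethyl 2-[3,5-bis(benzyloxy)-2-[(1S)-1-[(tert-butyldimethylsilyl)oxy]but-3-en-1-yl]phenyl]ethanethioate (fragment A)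
Conditions: EtSH, DCC, DMAP (cat.), CH2Cl2, 0 °C to rt
Reagents that add atoms: ethanethiol, CCS
Why: Steglich (DCC/DMAP) thioesterification gives a thioester whose benzylic α-CH2 can be enolised softly with a boron triflate and an amine and which can later be cleaved under neutral thiophilic conditions.

Step 6
Reactants: 2 methyl 2-[3,5-bis(benzyloxy)phenyl]acetate
Product: 10 2-[3,5-bis(benzyloxy)phenyl]acetic acid
Conditions: LiOH, THF/MeOH/H2O, rt; HCl work-up
Reagents that add atoms: LiOH, [Li+].[OH-]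
Why: Ester saponification to the arylacetic acid needed for acyl activation; no stereocentre.

Step 7
Reactants: 10 2-[3,5-bis(benzyloxy)phenyl]acetic acid; 11 2,2,6-trimethyl-4H-1,3-dioxin-4-one
Product: 14 6-[3-[3,5-bis(benzyloxy)phenyl]-2-oxopropyl]-2,2-dimethyl-4H-1,3-dioxin-4-one, via acyl imidazole 12 (not isolated), via lithium dienolate 13 (not isolated)
Conditions: 10, CDI, THF, rt; separately 11, LiN(iPr)2 (2.2 equiv), THF, −78 °C; combine, −78 to 0 °C; aq. NH4Cl
Reagents that add atoms: none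
Why: Crossed Claisen-type condensation in which the lithium dienolate of the dioxinone is acylated at its γ-carbon by the acyl imidazole (excess dienolate absorbs the acidic product), giving the masked 3,5-diketo acid; no stereocentre.

Step 8
Reactants: 14 6-[3-[3,5-bis(benzyloxy)phenyl]-2-oxopropyl]-2,2-dimethyl-4H-1,3-dioxin-4-one
Product: 16 6-[3,5-bis(benzyloxy)benzyl]-4-hydroxy-2H-pyran-2-one, via acylketene 15 (not isolated)
Conditions: toluene, 110 °C
Reagents that add atoms: none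
Why: Thermal retro-hetero-Diels–Alder loss of acetone unmasks an acylketene that is captured by the enol oxygen of the 5-keto group, the standard route to a 6-substituted 4-hydroxy-2-pyrone.

Step 9
Reactants: 16 6-[3,5-bis(benzyloxy)benzyl]-4-hydroxy-2H-pyran-2-one
Product: 17 4-(benzyloxy)-6-[3,5-bis(benzyloxy)benzyl]-2H-pyran-2-one
Conditions: BnOH, PPh3, DIAD, THF, 0 °C to rt
Reagents that add atoms: benzyl alcohol, OCc1ccccc1
Why: Mitsunobu alkylation of the acidic 4-OH (pKa about 5) gives the 4-benzyloxy-2-pyrone cleanly on oxygen, avoiding the C3-benzylation seen with benzyl halide and base.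

Step 10
Reactants: 17 4-(benzyloxy)-6-[3,5-bis(benzyloxy)benzyl]-2H-pyran-2-one
Product: 18 2,4-bis(benzyloxy)-6-[[4-(benzyloxy)-2-oxo-2H-pyran-6-yl]methyl]benzaldehyde (fragment B)
Conditions: POCl3, DMF, 0 °C to rt; then aq. NaOAc
Reagents that add atoms: N,N-dimethylformamide, CN(C)C=O; water, O
Why: Vilsmeier–Haack formylation again goes ortho to the benzylic arm of the dialkoxyarene (both ortho sites are equivalent), which is far more nucleophilic than the 4-alkoxy-2-pyrone, a vinylogous carbonate.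

Step 11
Reactants: 9 S-ethyl thioester (fragment A); 18 benzaldehyde (fragment B)
Product: 20 S-ethyl 3-[2,4-bis(benzyloxy)-6-[[4-(benzyloxy)-2-oxo-2H-pyran-6-yl]methyl]phenyl]-2-[3,5-bis(benzyloxy)-2-[(1S)-1-[(tert-butyldimethylsilyl)oxy]but-3-en-1-yl]phenyl]-3-hydroxypropanethioate (mixture at the two new centres), via boron enolate 19 (not isolated)
Conditions: 9, Bu2BOTf, iPr2NEt, CH2Cl2, −78 to 0 °C; then 18, −78 to 0 °C; pH 7 buffer/MeOH
Reagents that add atoms: none
Why: Key fragment union by an intermolecular boron-mediated aldol addition, in which the thioester is enolised softly (no strong base, so the acidic pyronylmethyl CH2 and the pyrone of 18 are spared) and its dibutylboron enolate adds to the hindered aldehyde through a closed transition state to form the C4–C9 bond; the two new centres are left as a mixture because C9 is oxidised in step 12 and C4 is re-made in steps 13 and 15.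

Step 12
Reactants: 20 β-hydroxy thioester
Product: 21 S-ethyl 3-[2,4-bis(benzyloxy)-6-[[4-(benzyloxy)-2-oxo-2H-pyran-6-yl]methyl]phenyl]-2-[3,5-bis(benzyloxy)-2-[(1S)-1-[(tert-butyldimethylsilyl)oxy]but-3-en-1-yl]phenyl]-3-oxopropanethioate
Conditions: Dess–Martin periodinane, pyridine, CH2Cl2, 0 °C to rt
Reagents that add atoms: none
Why: Dess–Martin oxidation of the secondary benzylic alcohol to the β-keto thioester under buffered conditions that leave thioester, silyl ether, alkene and pyrone alone.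

Step 13
Reactants: 21 β-keto thioester
Product: 23 1-[2,4-bis(benzyloxy)-6-[[4-(benzyloxy)-2-oxo-2H-pyran-6-yl]methyl]phenyl]-2-[3,5-bis(benzyloxy)-2-[(1S)-1-[(tert-butyldimethylsilyl)oxy]but-3-en-1-yl]phenyl]ethan-1-one, via β-keto acid 22 (not isolated)
Conditions: AgOCOCF3, 2,6-lutidine, THF/H2O, rt to 40 °C
Reagents that add atoms: none
Why: Thiophilic silver activation hydrolyses the thioester to the β-keto acid, which loses CO2 spontaneously (six-membered pericyclic decarboxylation) to leave the aryl benzyl ketone with C4 as CH2.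

Step 14
Reactants: 23 aryl benzyl ketone with the (1S)-silyloxybutenyl arm
Product: 24 (4S)-4-[2,4-bis(benzyloxy)-6-[2-[2,4-bis(benzyloxy)-6-[[4-(benzyloxy)-2-oxo-2H-pyran-6-yl]methyl]phenyl]-2-oxoethyl]phenyl]-4-[(tert-butyldimethylsilyl)oxy]butan-2-one
Conditions: PdCl2 (10 mol %), CuCl, O2 (1 atm), DMF/H2O, rt
Reagents that add atoms: water, O
Why: Wacker–Tsuji oxidation, in which Markovnikov hydroxypalladation of the terminal alkene gives the methyl ketone (C3 with its methyl), the pyrone and arenes being inert and the homoallylic silyl ether tolerated.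

Step 15
Reactants: 24 (4S)-silyloxy diketone
Product: 25 (1S,3R,4S)-6,8-bis(benzyloxy)-4-[2,4-bis(benzyloxy)-6-[[4-(benzyloxy)-2-oxo-2H-pyran-6-yl]methyl]benzoyl]-1-[(tert-butyldimethylsilyl)oxy]-3-methyl-1,2,3,4-tetrahydronaphthalen-3-ol
Conditions: LiN(SiMe3)2 (2.2 equiv), THF, −78 to −30 °C; AcOH quench at −78 °C
Reagents that add atoms: none
Why: Intramolecular (6-exo) aldol addition in which the second equivalent of base enolises the aryl benzyl ketone at C4 (the first is taken by the more acidic pyronylmethyl CH2, the methyl ketone staying un-enolised), and in the half-chair transition state the C1 silyloxy group, forced pseudoaxial by the peri OBn, makes a pseudoaxial methyl at C3 prohibitive (1,3-diaxial), so the new C–O bond forms cis to C1–O (3R from 1S), while lithium chelation between the new alkoxide and the C9 carbonyl places the aroyl group cis to it (4S); any C3 epimer is a diastereomer and is removed by chromatography.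

Step 16
Reactants: 25 silyl-protected aldol
Product: 26 (1S,3R,4S)-6,8-bis(benzyloxy)-4-[2,4-bis(benzyloxy)-6-[[4-(benzyloxy)-2-oxo-2H-pyran-6-yl]methyl]benzoyl]-3-methyl-1,2,3,4-tetrahydronaphthalene-1,3-diol
Conditions: Bu4NF, AcOH, THF, rt
Reagents that add atoms: none
Why: Fluoride desilylation buffered with acetic acid, so the tertiary β-hydroxy ketone neither reverts by retro-aldol nor epimerises at C4.

Step 17
Reactants: 26 1,3-diol
Product: 27 (3R,4S)-6,8-bis(benzyloxy)-4-[2,4-bis(benzyloxy)-6-[[4-(benzyloxy)-2-oxo-2H-pyran-6-yl]methyl]benzoyl]-3-hydroxy-3-methyl-3,4-dihydronaphthalen-1(2H)-one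
Conditions: Dess–Martin periodinane, pyridine, CH2Cl2, 0 °C
Reagents that add atoms: none
Why: Dess–Martin oxidation touches only the secondary benzylic C1 alcohol (the C3 alcohol is tertiary), turning the relay centre into the C1 ketone; C3 is quaternary, C4 is not enolised under these buffered conditions, and its cis arrangement (methyl anti to aroyl, O–H···O=C bond) is also the more stable one.

Step 18
Reactants: 27 pentabenzyl ether of the target
Product: 28 (3R,4S)-4-[2,4-dihydroxy-6-[(4-hydroxy-2-oxo-2H-pyran-6-yl)methyl]benzoyl]-3,6,8-trihydroxy-3-methyl-3,4-dihydronaphthalen-1(2H)-one (CNP0197349.1)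
Conditions: H2 (1 atm), 10% Pd/C, EtOAc/THF, rt
Reagents that add atoms: none
Why: Hydrogenolysis of all five benzyl ethers (four aryl, one pyronyl) under neutral conditions that avoid acid- or base-induced dehydration and retro-aldol of the β-hydroxy ketone; neither stereocentre is touched.

**Compound list**
1 | methyl 2-(3,5-dihydroxyphenyl)acetate | COC(=O)Cc1cc(O)cc(O)c1 | starting material
2 | methyl 2-[3,5-bis(benzyloxy)phenyl]acetate | COC(=O)Cc1cc(OCc2ccccc2)cc(OCc2ccccc2)c1 | intermediate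
3 | methyl 2-[3,5-bis(benzyloxy)-2-formylphenyl]acetate | COC(=O)Cc1cc(OCc2ccccc2)cc(OCc2ccccc2)c1C=O | intermediate
4 | methyl 2-[3,5-bis(benzyloxy)-2-[(1S)-1-hydroxybut-3-en-1-yl]phenyl]acetate | COC(=O)Cc1cc(OCc2ccccc2)cc(OCc2ccccc2)c1[C@@H](O)CC=C | intermediate
5 | (1S)-6,8-bis(benzyloxy)-1-(prop-2-en-1-yl)isochroman-3-one | C=CC[C@@H]1OC(=O)Cc2cc(OCc3ccccc3)cc(OCc3ccccc3)c12 | intermediate
6 | lithium 2-[3,5-bis(benzyloxy)-2-[(1S)-1-hydroxybut-3-en-1-yl]phenyl]acetate | [Li+].[O-]C(=O)Cc1cc(OCc2ccccc2)cc(OCc2ccccc2)c1[C@@H](O)CC=C | intermediate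
7 | tert-butyldimethylsilyl 2-[3,5-bis(benzyloxy)-2-[(1S)-1-[(tert-butyldimethylsilyl)oxy]but-3-en-1-yl]phenyl]acetate | CC(C)(C)[Si](C)(C)OC(=O)Cc1cc(OCc2ccccc2)cc(OCc2ccccc2)c1[C@@H](O[Si](C)(C)C(C)(C)C)CC=C | intermediate
8 | 2-[3,5-bis(benzyloxy)-2-[(1S)-1-[(tert-butyldimethylsilyl)oxy]but-3-en-1-yl]phenyl]acetic acid | OC(=O)Cc1cc(OCc2ccccc2)cc(OCc2ccccc2)c1[C@@H](O[Si](C)(C)C(C)(C)C)CC=C | intermediate
9 | S-ethyl 2-[3,5-bis(benzyloxy)-2-[(1S)-1-[(tert-butyldimethylsilyl)oxy]but-3-en-1-yl]phenyl]ethanethioate | CCSC(=O)Cc1cc(OCc2ccccc2)cc(OCc2ccccc2)c1[C@@H](O[Si](C)(C)C(C)(C)C)CC=C | intermediate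
10 | 2-[3,5-bis(benzyloxy)phenyl]acetic acid | OC(=O)Cc1cc(OCc2ccccc2)cc(OCc2ccccc2)c1 | intermediate
11 | 2,2,6-trimethyl-4H-1,3-dioxin-4-one | CC1=CC(=O)OC(C)(C)O1 | starting material
12 | 2-[3,5-bis(benzyloxy)phenyl]-1-(1H-imidazol-1-yl)ethan-1-one | O=C(Cc1cc(OCc2ccccc2)cc(OCc2ccccc2)c1)n1ccnc1 | intermediate
13 | lithium 2,2-dimethyl-6-methylidene-6H-1,3-dioxin-4-olate (dienolate of 11) | [Li]OC1=CC(=C)OC(C)(C)O1 | intermediate
14 | 6-[3-[3,5-bis(benzyloxy)phenyl]-2-oxopropyl]-2,2-dimethyl-4H-1,3-dioxin-4-one | CC1(C)OC(=O)C=C(CC(=O)Cc2cc(OCc3ccccc3)cc(OCc3ccccc3)c2)O1 | intermediate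
15 | 6-[3,5-bis(benzyloxy)phenyl]hex-1-ene-1,3,5-trione (acylketene) | O=C=CC(=O)CC(=O)Cc1cc(OCc2ccccc2)cc(OCc2ccccc2)c1 | intermediate
16 | 6-[3,5-bis(benzyloxy)benzyl]-4-hydroxy-2H-pyran-2-one | O=c1cc(O)cc(Cc2cc(OCc3ccccc3)cc(OCc3ccccc3)c2)o1 | intermediate
17 | 4-(benzyloxy)-6-[3,5-bis(benzyloxy)benzyl]-2H-pyran-2-one | O=c1cc(OCc2ccccc2)cc(Cc2cc(OCc3ccccc3)cc(OCc3ccccc3)c2)o1 | intermediate
18 | 2,4-bis(benzyloxy)-6-[[4-(benzyloxy)-2-oxo-2H-pyran-6-yl]methyl]benzaldehyde | O=Cc1c(OCc2ccccc2)cc(OCc2ccccc2)cc1Cc1cc(OCc2ccccc2)cc(=O)o1 | intermediate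
19 | dibutylboron enolate of thioester 9 | CCCCB(CCCC)OC(SCC)=Cc1cc(OCc2ccccc2)cc(OCc2ccccc2)c1[C@@H](O[Si](C)(C)C(C)(C)C)CC=C | intermediate
20 | S-ethyl 3-[2,4-bis(benzyloxy)-6-[[4-(benzyloxy)-2-oxo-2H-pyran-6-yl]methyl]phenyl]-2-[3,5-bis(benzyloxy)-2-[(1S)-1-[(tert-butyldimethylsilyl)oxy]but-3-en-1-yl]phenyl]-3-hydroxypropanethioate (mixture at C2 and C3 of the chain) | CCSC(=O)C(c1cc(OCc2ccccc2)cc(OCc2ccccc2)c1[C@@H](O[Si](C)(C)C(C)(C)C)CC=C)C(O)c1c(OCc2ccccc2)cc(OCc2ccccc2)cc1Cc1cc(OCc2ccccc2)cc(=O)o1 | intermediate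
21 | S-ethyl 3-[2,4-bis(benzyloxy)-6-[[4-(benzyloxy)-2-oxo-2H-pyran-6-yl]methyl]phenyl]-2-[3,5-bis(benzyloxy)-2-[(1S)-1-[(tert-butyldimethylsilyl)oxy]but-3-en-1-yl]phenyl]-3-oxopropanethioate | CCSC(=O)C(c1cc(OCc2ccccc2)cc(OCc2ccccc2)c1[C@@H](O[Si](C)(C)C(C)(C)C)CC=C)C(=O)c1c(OCc2ccccc2)cc(OCc2ccccc2)cc1Cc1cc(OCc2ccccc2)cc(=O)o1 | intermediate
22 | 3-[2,4-bis(benzyloxy)-6-[[4-(benzyloxy)-2-oxo-2H-pyran-6-yl]methyl]phenyl]-2-[3,5-bis(benzyloxy)-2-[(1S)-1-[(tert-butyldimethylsilyl)oxy]but-3-en-1-yl]phenyl]-3-oxopropanoic acid | OC(=O)C(c1cc(OCc2ccccc2)cc(OCc2ccccc2)c1[C@@H](O[Si](C)(C)C(C)(C)C)CC=C)C(=O)c1c(OCc2ccccc2)cc(OCc2ccccc2)cc1Cc1cc(OCc2ccccc2)cc(=O)o1 | intermediate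
23 | 1-[2,4-bis(benzyloxy)-6-[[4-(benzyloxy)-2-oxo-2H-pyran-6-yl]methyl]phenyl]-2-[3,5-bis(benzyloxy)-2-[(1S)-1-[(tert-butyldimethylsilyl)oxy]but-3-en-1-yl]phenyl]ethan-1-one | C=CC[C@H](O[Si](C)(C)C(C)(C)C)c1c(OCc2ccccc2)cc(OCc2ccccc2)cc1CC(=O)c1c(OCc2ccccc2)cc(OCc2ccccc2)cc1Cc1cc(OCc2ccccc2)cc(=O)o1 | intermediate
24 | (4S)-4-[2,4-bis(benzyloxy)-6-[2-[2,4-bis(benzyloxy)-6-[[4-(benzyloxy)-2-oxo-2H-pyran-6-yl]methyl]phenyl]-2-oxoethyl]phenyl]-4-[(tert-butyldimethylsilyl)oxy]butan-2-one | CC(=O)C[C@H](O[Si](C)(C)C(C)(C)C)c1c(OCc2ccccc2)cc(OCc2ccccc2)cc1CC(=O)c1c(OCc2ccccc2)cc(OCc2ccccc2)cc1Cc1cc(OCc2ccccc2)cc(=O)o1 | intermediate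
25 | (1S,3R,4S)-6,8-bis(benzyloxy)-4-[2,4-bis(benzyloxy)-6-[[4-(benzyloxy)-2-oxo-2H-pyran-6-yl]methyl]benzoyl]-1-[(tert-butyldimethylsilyl)oxy]-3-methyl-1,2,3,4-tetrahydronaphthalen-3-ol | C[C@@]1(O)C[C@H](O[Si](C)(C)C(C)(C)C)c2c(OCc3ccccc3)cc(OCc3ccccc3)cc2[C@@H]1C(=O)c1c(OCc2ccccc2)cc(OCc2ccccc2)cc1Cc1cc(OCc2ccccc2)cc(=O)o1 | intermediate
26 | (1S,3R,4S)-6,8-bis(benzyloxy)-4-[2,4-bis(benzyloxy)-6-[[4-(benzyloxy)-2-oxo-2H-pyran-6-yl]methyl]benzoyl]-3-methyl-1,2,3,4-tetrahydronaphthalene-1,3-diol | C[C@@]1(O)C[C@H](O)c2c(OCc3ccccc3)cc(OCc3ccccc3)cc2[C@@H]1C(=O)c1c(OCc2ccccc2)cc(OCc2ccccc2)cc1Cc1cc(OCc2ccccc2)cc(=O)o1 | intermediate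
27 | (3R,4S)-6,8-bis(benzyloxy)-4-[2,4-bis(benzyloxy)-6-[[4-(benzyloxy)-2-oxo-2H-pyran-6-yl]methyl]benzoyl]-3-hydroxy-3-methyl-3,4-dihydronaphthalen-1(2H)-one | C[C@@]1(O)CC(=O)c2c(OCc3ccccc3)cc(OCc3ccccc3)cc2[C@@H]1C(=O)c1c(OCc2ccccc2)cc(OCc2ccccc2)cc1Cc1cc(OCc2ccccc2)cc(=O)o1 | intermediate
28 | (3R,4S)-4-[2,4-dihydroxy-6-[(4-hydroxy-2-oxo-2H-pyran-6-yl)methyl]benzoyl]-3,6,8-trihydroxy-3-methyl-3,4-dihydronaphthalen-1(2H)-one | C[C@@]1(O)CC(=O)c2c(O)cc(O)cc2[C@@H]1C(=O)c1c(O)cc(O)cc1Cc1cc(O)cc(=O)o1 | target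

**Totals**
Total step count: 18. Longest linear sequence: 14 steps (1, 6 to 10, then 11 to 18).

**Steps most likely to fail**

Step 11, the fragment union. The aldol joins an ortho-substituted arylacetic thioester enolate to a 2,6-disubstituted, electron-rich benzaldehyde that also carries an acidic pyronylmethyl CH2, so it may be slow or stall. The fallback sets out from aldehyde 18 (with thioester 9) and comes back at β-keto thioester 21. Pinnick oxidation of 18 (NaClO2, NaH2PO4, 2-methylbut-2-ene) gives 2,4-bis(benzyloxy)-6-[[4-(benzyloxy)-2-oxo-2H-pyran-6-yl]methyl]benzoic acid F1. Oxalyl chloride with catalytic DMF converts it into the corresponding benzoyl chloride F2. A crossed Claisen condensation, with soft enolisation of 9 by MgBr2·OEt2 and iPr2NEt in CH2Cl2 and C-acylation by F2, then gives 21 directly, so step 12 is not needed.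

Step 15, the ring-closing aldol. Possible failures are E1cB loss of the silyloxy group from the β-silyloxy ketone, incomplete 1,3-induction at C3, or a C4 epimer. A C4 epimer would converge on the cis isomer at the stage of 27 with Et3N in CH2Cl2, where only C4–H is acidic. The fallback sets out from 24 and comes back at diol 26. Desilylation (Bu4NF, AcOH) gives the free hydroxy diketone (4S)-4-[2,4-bis(benzyloxy)-6-[2-[2,4-bis(benzyloxy)-6-[[4-(benzyloxy)-2-oxo-2H-pyran-6-yl]methyl]phenyl]-2-oxoethyl]phenyl]-4-hydroxybutan-2-one F3. This is cyclised with MgBr2·OEt2 and iPr2NEt, where magnesium bridges the C1 oxygen and the C3 carbonyl in a six-membered chelate, so the softly formed C4 enolate closes the ring with the new C3–O syn to C1–O. That gives 26 without step 16.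

Step 18, the global debenzylation. The 2-pyrone double bonds or the aryl ketones may be reduced, or the hydrogenolysis may be sluggish on the hindered ethers. The fallback sets out from 27 and comes back at 28. It uses Lewis-acid debenzylation with BCl3 and pentamethylbenzene as cation scavenger in CH2Cl2 at −78 °C, quenched cold with MeOH, and makes no new compound.

**Further compounds**
F1 | step 11 | 2,4-bis(benzyloxy)-6-[[4-(benzyloxy)-2-oxo-2H-pyran-6-yl]methyl]benzoic acid | OC(=O)c1c(OCc2ccccc2)cc(OCc2ccccc2)cc1Cc1cc(OCc2ccccc2)cc(=O)o1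
F2 | step 11 | 2,4-bis(benzyloxy)-6-[[4-(benzyloxy)-2-oxo-2H-pyran-6-yl]methyl]benzoyl chloride | O=C(Cl)c1c(OCc2ccccc2)cc(OCc2ccccc2)cc1Cc1cc(OCc2ccccc2)cc(=O)o1
F3 | step 15 | (4S)-4-[2,4-bis(benzyloxy)-6-[2-[2,4-bis(benzyloxy)-6-[[4-(benzyloxy)-2-oxo-2H-pyran-6-yl]methyl]phenyl]-2-oxoethyl]phenyl]-4-hydroxybutan-2-one | CC(=O)C[C@H](O)c1c(OCc2ccccc2)cc(OCc2ccccc2)cc1CC(=O)c1c(OCc2ccccc2)cc(OCc2ccccc2)cc1Cc1cc(OCc2ccccc2)cc(=O)o1
F0 | step 18 | none | none
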